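Ring A of the target carries OH and CHO on adjacent carbons, with the CHO carbon wedged between the C–OH carbon and the carbon bonded to the diaryl ether oxygen of the seven-membered ring. Both substituents are therefore put in last and together: the two adjacent ring A carbons are unmasked as an aryne, and N,N-dimethylformamide inserts its C=O bond across it, oxygen on one carbon and carbon on the other, to leave OH and CHO after hydrolysis. The precursor is the complete, protected depsidone–phthalide (acetate in place, ring B phenol and the (S) lactol as 4-methoxybenzyl ether and acetal) bearing SiMe3 and OTf on those two ring A carbons.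

Key step: step 19

Assumption: the free (S) lactol of 30 (a 3-hydroxyphthalide) is taken to keep its configuration in cold, neutral, aprotic media; because it can equilibrate through the ring-opened formyl acid in base or hot protic solvent, step 20 and the isolation avoid both.

Remark: N-halosuccinimides attack orsellinates mainly beside the methyl group, so the halogen needed between the two oxygens of ring A is introduced as iodine under aqueous hydrogencarbonate, and silicon is installed before the rings are joined, when the only electrophile present is a hindered ester.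

Step 1
Reactants: 1 orsellinic acid (2,4-dihydroxy-6-methylbenzoic acid)
Product: 2 allyl 2,4-dihydroxy-6-methylbenzoate
Conditions: allyl bromide (1.05 equiv), KHCO3, DMF, rt
Reagents that add atoms: allyl bromide, C=CCBr
Why: SN2 O-alkylation of the carboxylate, since hydrogencarbonate ionises only the acid and leaves both phenols free; the allyl ester is chosen because zerovalent palladium can later remove it beside an acetate, an acetal and an aryl ester.

Step 2
Reactants: 2 allyl 2,4-dihydroxy-6-methylbenzoate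
Product: 3 allyl 2,4-dihydroxy-3-iodo-6-methylbenzoate
Conditions: I2 (1.05 equiv), NaHCO3, THF/H2O, 0 °C
Reagents that add atoms: iodine, II
Why: Electrophilic aromatic iodination of the resorcinol monoanion, which under aqueous hydrogencarbonate goes to the carbon between the two oxygens (the behaviour used to make 2-iodoresorcinol), the other open site being shielded by the neighbouring methyl group.

Step 3
Reactants: 3 allyl 2,4-dihydroxy-3-iodo-6-methylbenzoate
Product: 6 allyl 2,4-dihydroxy-6-methyl-3-(trimethylsilyl)benzoate, via bis(trimethylsilyl) ether 4 (not isolated), via lithium phenoxide silyl ether 5 (not isolated)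
Conditions: HMDS (neat), 80 °C, then evaporate; n-BuLi (1.1 equiv), THF, −78 °C; sat. aq NH4Cl, rt
Reagents that add atoms: hexamethyldisilazane, C[Si](C)(C)N[Si](C)(C)C
Why: Retro-Brook rearrangement, in which iodine–lithium exchange at −78 °C outruns attack on the doubly ortho-substituted ester, the aryllithium takes silicon from a neighbouring oxygen (1,3 O-to-C shift) and the remaining O–Si bond is hydrolysed on work-up.

Step 4
Reactants: 6 allyl 2,4-dihydroxy-6-methyl-3-(trimethylsilyl)benzoate
Product: 7 allyl 4-(allyloxy)-2-hydroxy-6-methyl-3-(trimethylsilyl)benzoate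
Conditions: allyl bromide (1.1 equiv), K2CO3, acetone, rt
Reagents that add atoms: allyl bromide, C=CCBr
Why: Williamson ether synthesis at the more acidic, unchelated 4-OH, while the 2-OH, hydrogen-bonded to the ester carbonyl, stays free for the diaryl ether coupling.

Step 5
Reactants: 8 methyl 5-bromo-2,4-dihydroxybenzoate
Product: 9 methyl 4-(allyloxy)-5-bromo-2-hydroxybenzoate
Conditions: allyl bromide (1.05 equiv), K2CO3, acetone, 40 °C
Reagents that add atoms: allyl bromide, C=CCBr
Why: Williamson ether synthesis selective for the 4-OH (para to the ester, ortho to bromine, not chelated) over the hydrogen-bonded 2-OH.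

Step 6
Reactants: 9 methyl 4-(allyloxy)-5-bromo-2-hydroxybenzoate
Product: 10 methyl 4-(allyloxy)-5-bromo-3-formyl-2-hydroxybenzoate
Conditions: MgCl2, Et3N, paraformaldehyde, MeCN, reflux; 1 M HCl work-up
Reagents that add atoms: formaldehyde (as paraformaldehyde), C=O
Why: Casnati–Skattebøl ortho-formylation of the magnesium phenoxide, for which the carbon between the two oxygens is the only open ortho position (para is blocked by bromine) and a second formaldehyde accepts hydride to give the aldehyde.

Step 7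
Reactants: 10 methyl 4-(allyloxy)-5-bromo-3-formyl-2-hydroxybenzoate
Product: 11 methyl 4-(allyloxy)-5-bromo-3-formyl-2-(4-methoxybenzyloxy)benzoate
Conditions: PMBCl, K2CO3, Bu4NI (cat.), DMF, 50 °C
Reagents that add atoms: 4-methoxybenzyl chloride, COc1ccc(CCl)cc1
Why: Williamson etherification of the remaining phenol, which is acidic because it sits between two carbonyl groups; this ether stays on until the last step so that no phenoxide can form beside the future acetoxymethyl group.

Step 8
Reactants: 11 methyl 4-(allyloxy)-5-bromo-3-formyl-2-(4-methoxybenzyloxy)benzoate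
Product: 12 methyl 4-(allyloxy)-5-bromo-3-(hydroxymethyl)-2-(4-methoxybenzyloxy)benzoate
Conditions: NaBH4, THF/MeOH, 0 °C
Reagents that add atoms: none
Why: Borohydride reduction of the aldehyde, the benzoate ester being inert to NaBH4 at 0 °C.

Step 9
Reactants: 12 methyl 4-(allyloxy)-5-bromo-3-(hydroxymethyl)-2-(4-methoxybenzyloxy)benzoate
Product: 13 methyl 4-(allyloxy)-5-bromo-3-[(tert-butyldimethylsilyloxy)methyl]-2-(4-methoxybenzyloxy)benzoate
Conditions: TBSCl, imidazole, DMF, rt
Reagents that add atoms: tert-butyldimethylsilyl chloride, CC(C)(C)[Si](C)(C)Cl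
Why: Silyl ether formation, which hides the hydroxyl from the amide base of step 10 and, unlike an acetate, cannot be expelled as an o-quinone methide leaving group while the neighbouring ring B phenol is free (steps 14 and 15).

Step 10
Reactants: 13 methyl 4-(allyloxy)-5-bromo-3-[(tert-butyldimethylsilyloxy)methyl]-2-(4-methoxybenzyloxy)benzoate
Product: 16 methyl 4-(allyloxy)-5-bromo-6-formyl-2-(4-methoxybenzyloxy)-3-[(tert-butyldimethylsilyloxy)methyl]benzoate, via arylmagnesium chloride 14 (not isolated), via magnesium hemiaminal alkoxide 15 (not isolated)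
Conditions: TMPMgCl·LiCl (1.3 equiv), THF, −20 to 0 °C; DMF (3 equiv), −20 °C to rt; aq NH4Cl
Reagents that add atoms: N,N-dimethylformamide, CN(C)C=O
Why: Directed ortho-magnesiation with the Knochel–Hauser base at the only ring C–H, acidified by the flanking ester and bromine, followed by formylation of the arylmagnesium with DMF (Bouveault aldehyde synthesis); the magnesium amide neither exchanges the bromide nor adds to the ester.

Step 11
Reactants: 7 allyl 4-(allyloxy)-2-hydroxy-6-methyl-3-(trimethylsilyl)benzoate; 16 methyl 4-(allyloxy)-5-bromo-6-formyl-2-(4-methoxybenzyloxy)-3-[(tert-butyldimethylsilyloxy)methyl]benzoate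
Product: 17 allyl 4-(allyloxy)-2-[6-(allyloxy)-2-formyl-3-(methoxycarbonyl)-4-(4-methoxybenzyloxy)-5-[(tert-butyldimethylsilyloxy)methyl]phenoxy]-6-methyl-3-(trimethylsilyl)benzoate
Conditions: CuI (20 mol %), picolinic acid (40 mol %), K3PO4, DMSO, 90 °C
Reagents that add atoms: none
Why: Ullmann-type copper-catalysed O-arylation of the ring A phenol by the ring B bromide, whose ortho formyl group activates the C–Br bond, with a picolinate-ligated copper system developed for diaryl ethers that carry ortho substituents on both partners.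

Step 12
Reactants: 17 diaryl ether (ring B methyl ester beside CHO)
Product: 18 allyl 4-(allyloxy)-2-{[5-(allyloxy)-3-hydroxy-7-(4-methoxybenzyloxy)-1-oxo-6-[(tert-butyldimethylsilyloxy)methyl]-1,3-dihydroisobenzofuran-4-yl]oxy}-6-methyl-3-(trimethylsilyl)benzoate (racemic lactol)
Conditions: LiOH (1.5 equiv), THF/H2O, 0 °C; cold 1 M HCl to pH 3
Reagents that add atoms: lithium hydroxide, [Li+].[OH-]
Why: Saponification with neighbouring-group participation (hydroxide adds to the ortho aldehyde and the alkoxide expels methoxide from the ester), so the ring B methyl ester falls at 0 °C while the doubly ortho-substituted allyl ester of ring A survives; acidification closes the formyl acid to the 3-hydroxyphthalide as a racemate, whose configuration is settled in step 18.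

Step 13
Reactants: 18 racemic lactol
Product: 19 allyl 4-(allyloxy)-2-{[5-(allyloxy)-3,7-bis(4-methoxybenzyloxy)-1-oxo-6-[(tert-butyldimethylsilyloxy)methyl]-1,3-dihydroisobenzofuran-4-yl]oxy}-6-methyl-3-(trimethylsilyl)benzoate (racemic acetal)
Conditions: 4-methoxybenzyl alcohol (3 equiv), PPTS (10 mol %), 4 Å MS, ClCH2CH2Cl, 50 °C
Reagents that add atoms: 4-methoxybenzyl alcohol, COc1ccc(CO)cc1
Why: Acid-catalysed acetalisation of the lactol (pseudo-ester formation) through the phthalidyl oxocarbenium ion, driven by molecular sieves under a pyridinium acid too weak to cleave the silyl ether or the aryl–silicon bond; the acetal is still racemic.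

Step 14
Reactants: 19 racemic acetal
Product: 20 4-hydroxy-2-{[5-hydroxy-3,7-bis(4-methoxybenzyloxy)-1-oxo-6-[(tert-butyldimethylsilyloxy)methyl]-1,3-dihydroisobenzofuran-4-yl]oxy}-6-methyl-3-(trimethylsilyl)benzoic acid (racemic)
Conditions: Pd(PPh3)4 (5 mol %), TolSO2Na (4 equiv), THF/H2O, rt; cold 0.5 M HCl to pH 3–4
Reagents that add atoms: none
Why: Tsuji–Trost deallylation, in which zerovalent palladium ionises the allyl ester and both aryl allyl ethers and the sulfinate traps the π-allyl complexes, a near-neutral method that spares the silyl groups, both 4-methoxybenzyl groups and the acetal.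

Step 15
Reactants: 20 racemic hydroxy acid
Product: 21 rac-5-[(tert-butyldimethylsilyloxy)methyl]-10-hydroxy-1,4-bis(4-methoxybenzyloxy)-8-methyl-11-(trimethylsilyl)-1H-isobenzofuro[4,5-b][1,4]benzodioxepine-3,7-dione
Conditions: EDCI·HCl (1.5 equiv), DMAP (0.3 equiv), CH2Cl2 (5 mM), rt
Reagents that add atoms: none
Why: Steglich-type carbodiimide lactonisation that closes the seven-membered depsidone ring, because only the ring B phenol ortho to the ether oxygen can reach the activated acid, while high dilution and the silyl group beside the ring A phenol hold back intermolecular acylation.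

Step 16
Reactants: 21 racemic depsidone silyl ether
Product: 22 rac-10-hydroxy-5-(hydroxymethyl)-1,4-bis(4-methoxybenzyloxy)-8-methyl-11-(trimethylsilyl)-1H-isobenzofuro[4,5-b][1,4]benzodioxepine-3,7-dione
Conditions: HF·pyridine, pyridine, THF, 0 °C to rt
Reagents that add atoms: none
Why: Cleavage of the primary silyl ether by buffered hydrogen fluoride, which leaves the aryl–SiMe3 bond (no leaving group beside it yet), the aryl ester and the acetal intact; a free hydroxymethyl group next to the depsidone ester oxygen is a stable arrangement.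

Step 17
Reactants: 22 racemic phenol alcohol
Product: 24 rac-[1,4-bis(4-methoxybenzyloxy)-8-methyl-3,7-dioxo-10-(trifluoromethanesulfonyloxy)-11-(trimethylsilyl)-1,3-dihydro-7H-isobenzofuro[4,5-b][1,4]benzodioxepin-5-yl]methyl acetate, via triflate alcohol 23 (not isolated)
Conditions: PhNTf2 (1.2 equiv), Et3N, DMAP (cat.), CH2Cl2, 0 °C to rt; then Ac2O (1.5 equiv), rt
Reagents that add atoms: N-phenylbis(trifluoromethanesulfonimide), O=S(=O)(N(c1ccccc1)S(=O)(=O)C(F)(F)F)C(F)(F)F; acetic anhydride, CC(=O)OC(C)=O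
Why: Phenol triflation followed by alcohol acetylation in one flask, since the triflimide reagent sulfonylates only the phenoxide and leaves the primary alcohol for the anhydride, and no fluoride or strong base is present once silicon and triflate are neighbours.

Step 18
Reactants: 24 racemic silyl triflate
Product: 25 [(1S)-1,4-bis(4-methoxybenzyloxy)-8-methyl-3,7-dioxo-10-(trifluoromethanesulfonyloxy)-11-(trimethylsilyl)-1,3-dihydro-7H-isobenzofuro[4,5-b][1,4]benzodioxepin-5-yl]methyl acetate
Conditions: preparative HPLC on amylose tris(3,5-dimethylphenylcarbamate)/silica, hexane/i-PrOH; (S) isomer collected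
Reagents that add atoms: none
Why: Chromatographic resolution on a chiral stationary phase, which fixes the acetal stereocentre by separating the enantiomers; the (S) isomer is to be assigned by X-ray diffraction (S and Si as anomalous scatterers) and the (R) isomer can be racemised with 4-methoxybenzyl alcohol and PPTS and recycled.

Step 19
Reactants: 25 (S) silyl triflate
Product: 29 [(1S)-11-formyl-10-hydroxy-1,4-bis(4-methoxybenzyloxy)-8-methyl-3,7-dioxo-1,3-dihydro-7H-isobenzofuro[4,5-b][1,4]benzodioxepin-5-yl]methyl acetate, via ring A aryne 26 (not isolated), via benzoxete adduct 27 (not isolated), via quinone methide aminal 28 (not isolated)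
Conditions: CsF (3 equiv), dry DMF (solvent), 0 °C to rt; then cold aq citric acid (pH 4), 0 °C
Reagents that add atoms: N,N-dimethylformamide, CN(C)C=O; water, O
Why: Desilylation by fluoride with loss of triflate unmasks a triple bond between the two adjacent ring A carbons that carried SiMe3 and OTf. DMF, present as solvent, adds through its carbonyl oxygen to the aryne carbon distal to the aryloxy group, the aryl anion collapses onto the iminium carbon (formal [2+2] to a benzoxete), ring opening gives an o-quinone methide aminal, and aqueous acid converts this into phenol and aldehyde. The closest known reaction type is the insertion of arynes into the C=O bond of formamides, which gives salicylaldehydes after hydrolysis. No ring of the product is closed and no stereocentre is formed; the (S) acetal is a spectator because nothing in the medium ionises its C–O bonds. The selectivity needed is regiochemical, and it is secured by the inductively withdrawing ether oxygen beside one aryne carbon, which polarises the triple bond so that oxygen enters at the distal carbon and the formyl carbon lands between the two ring oxygens. Chemoselectivity rests on DMF being in vast excess, on the capped ring B phenol, and on the cold acidic quench, which protonates the liberated dimethylamine before it can open the aryl ester or the acetate.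

Step 20
Reactants: 29 protected galbinic acid
Product: 30 galbinic acid, [(1S)-11-formyl-1,4,10-trihydroxy-8-methyl-3,7-dioxo-1,3-dihydro-7H-isobenzofuro[4,5-b][1,4]benzodioxepin-5-yl]methyl acetate
Conditions: DDQ (3 equiv), CH2Cl2/pH 7 phosphate buffer (10:1), 0 °C to rt; filtration, no basic wash
Reagents that add atoms: none
Why: Oxidative cleavage of both 4-methoxybenzyl groups, in which DDQ abstracts hydride from each 4-methoxybenzylic CH2 and water collapses the oxocarbenium ions to 4-methoxybenzaldehyde, so the phenol oxygen and the lactol oxygen never leave their carbons and the (S) centre is not touched.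

Compound list
1 | orsellinic acid (2,4-dihydroxy-6-methylbenzoic acid) | Cc1cc(O)cc(O)c1C(=O)O | starting material
2 | allyl 2,4-dihydroxy-6-methylbenzoate | C=CCOC(=O)c1c(C)cc(O)cc1O | intermediate
3 | allyl 2,4-dihydroxy-3-iodo-6-methylbenzoate | C=CCOC(=O)c1c(C)cc(O)c(I)c1O | intermediate
4 | allyl 3-iodo-6-methyl-2,4-bis(trimethylsilyloxy)benzoate (not isolated) | C=CCOC(=O)c1c(C)cc(O[Si](C)(C)C)c(I)c1O[Si](C)(C)C | intermediate
5 | lithium salt of allyl 4-hydroxy-6-methyl-3-(trimethylsilyl)-2-(trimethylsilyloxy)benzoate (not isolated; drawn as the 4-olate, the 2-olate isomer behaves alike) | C=CCOC(=O)c1c(C)cc([O-])c([Si](C)(C)C)c1O[Si](C)(C)C.[Li+] | intermediate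
6 | allyl 2,4-dihydroxy-6-methyl-3-(trimethylsilyl)benzoate | C=CCOC(=O)c1c(C)cc(O)c([Si](C)(C)C)c1O | intermediate
7 | allyl 4-(allyloxy)-2-hydroxy-6-methyl-3-(trimethylsilyl)benzoate | C=CCOC(=O)c1c(C)cc(OCC=C)c([Si](C)(C)C)c1O | intermediate
8 | methyl 5-bromo-2,4-dihydroxybenzoate | COC(=O)c1cc(Br)c(O)cc1O | starting material
9 | methyl 4-(allyloxy)-5-bromo-2-hydroxybenzoate | COC(=O)c1cc(Br)c(OCC=C)cc1O | intermediate
10 | methyl 4-(allyloxy)-5-bromo-3-formyl-2-hydroxybenzoate | COC(=O)c1cc(Br)c(OCC=C)c(C=O)c1O | intermediate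
11 | methyl 4-(allyloxy)-5-bromo-3-formyl-2-(4-methoxybenzyloxy)benzoate | COC(=O)c1cc(Br)c(OCC=C)c(C=O)c1OCc1ccc(OC)cc1 | intermediate
12 | methyl 4-(allyloxy)-5-bromo-3-(hydroxymethyl)-2-(4-methoxybenzyloxy)benzoate | COC(=O)c1cc(Br)c(OCC=C)c(CO)c1OCc1ccc(OC)cc1 | intermediate
13 | methyl 4-(allyloxy)-5-bromo-3-[(tert-butyldimethylsilyloxy)methyl]-2-(4-methoxybenzyloxy)benzoate | COC(=O)c1cc(Br)c(OCC=C)c(CO[Si](C)(C)C(C)(C)C)c1OCc1ccc(OC)cc1 | intermediate
14 | chloro{3-(allyloxy)-2-bromo-4-[(tert-butyldimethylsilyloxy)methyl]-6-(methoxycarbonyl)-5-(4-methoxybenzyloxy)phenyl}magnesium (not isolated) | COC(=O)c1c([Mg]Cl)c(Br)c(OCC=C)c(CO[Si](C)(C)C(C)(C)C)c1OCc1ccc(OC)cc1 | intermediate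
15 | chloromagnesium alkoxide of the DMF adduct of 14, ArCH(NMe2)OMgCl (not isolated) | COC(=O)c1c(C(O[Mg]Cl)N(C)C)c(Br)c(OCC=C)c(CO[Si](C)(C)C(C)(C)C)c1OCc1ccc(OC)cc1 | intermediate
16 | methyl 4-(allyloxy)-5-bromo-6-formyl-2-(4-methoxybenzyloxy)-3-[(tert-butyldimethylsilyloxy)methyl]benzoate | COC(=O)c1c(C=O)c(Br)c(OCC=C)c(CO[Si](C)(C)C(C)(C)C)c1OCc1ccc(OC)cc1 | intermediate
17 | allyl 4-(allyloxy)-2-[6-(allyloxy)-2-formyl-3-(methoxycarbonyl)-4-(4-methoxybenzyloxy)-5-[(tert-butyldimethylsilyloxy)methyl]phenoxy]-6-methyl-3-(trimethylsilyl)benzoate | C=CCOC(=O)c1c(C)cc(OCC=C)c([Si](C)(C)C)c1Oc1c(C=O)c(C(=O)OC)c(OCc2ccc(OC)cc2)c(CO[Si](C)(C)C(C)(C)C)c1OCC=C | intermediate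
18 | allyl 4-(allyloxy)-2-{[5-(allyloxy)-3-hydroxy-7-(4-methoxybenzyloxy)-1-oxo-6-[(tert-butyldimethylsilyloxy)methyl]-1,3-dihydroisobenzofuran-4-yl]oxy}-6-methyl-3-(trimethylsilyl)benzoate, racemic | C=CCOC(=O)c1c(C)cc(OCC=C)c([Si](C)(C)C)c1Oc1c2C(O)OC(=O)c2c(OCc2ccc(OC)cc2)c(CO[Si](C)(C)C(C)(C)C)c1OCC=C | intermediate
19 | allyl 4-(allyloxy)-2-{[5-(allyloxy)-3,7-bis(4-methoxybenzyloxy)-1-oxo-6-[(tert-butyldimethylsilyloxy)methyl]-1,3-dihydroisobenzofuran-4-yl]oxy}-6-methyl-3-(trimethylsilyl)benzoate, racemic | C=CCOC(=O)c1c(C)cc(OCC=C)c([Si](C)(C)C)c1Oc1c2C(OCc3ccc(OC)cc3)OC(=O)c2c(OCc2ccc(OC)cc2)c(CO[Si](C)(C)C(C)(C)C)c1OCC=C | intermediate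
20 | 4-hydroxy-2-{[5-hydroxy-3,7-bis(4-methoxybenzyloxy)-1-oxo-6-[(tert-butyldimethylsilyloxy)methyl]-1,3-dihydroisobenzofuran-4-yl]oxy}-6-methyl-3-(trimethylsilyl)benzoic acid, racemic | OC(=O)c1c(C)cc(O)c([Si](C)(C)C)c1Oc1c2C(OCc3ccc(OC)cc3)OC(=O)c2c(OCc2ccc(OC)cc2)c(CO[Si](C)(C)C(C)(C)C)c1O | intermediate
21 | rac-5-[(tert-butyldimethylsilyloxy)methyl]-10-hydroxy-1,4-bis(4-methoxybenzyloxy)-8-methyl-11-(trimethylsilyl)-1H-isobenzofuro[4,5-b][1,4]benzodioxepine-3,7-dione (depsidone; ring A 10-OH beside 11-SiMe3; ring B 4-OPMB and 5-CH2OTBS; C1 is the PMB acetal carbon) | CC(C)(C)[Si](C)(C)OCc1c(OCc4ccc(OC)cc4)c2c(c3c1OC(=O)c1c(C)cc(O)c([Si](C)(C)C)c1O3)C(OCc6ccc(OC)cc6)OC2=O | intermediate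
22 | rac-10-hydroxy-5-(hydroxymethyl)-1,4-bis(4-methoxybenzyloxy)-8-methyl-11-(trimethylsilyl)-1H-isobenzofuro[4,5-b][1,4]benzodioxepine-3,7-dione | OCc1c(OCc4ccc(OC)cc4)c2c(c3c1OC(=O)c1c(C)cc(O)c([Si](C)(C)C)c1O3)C(OCc6ccc(OC)cc6)OC2=O | intermediate
23 | rac-5-(hydroxymethyl)-1,4-bis(4-methoxybenzyloxy)-8-methyl-3,7-dioxo-11-(trimethylsilyl)-1,3-dihydro-7H-isobenzofuro[4,5-b][1,4]benzodioxepin-10-yl trifluoromethanesulfonate (not isolated) | OCc1c(OCc4ccc(OC)cc4)c2c(c3c1OC(=O)c1c(C)cc(OS(=O)(=O)C(F)(F)F)c([Si](C)(C)C)c1O3)C(OCc6ccc(OC)cc6)OC2=O | intermediate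
24 | rac-[1,4-bis(4-methoxybenzyloxy)-8-methyl-3,7-dioxo-10-(trifluoromethanesulfonyloxy)-11-(trimethylsilyl)-1,3-dihydro-7H-isobenzofuro[4,5-b][1,4]benzodioxepin-5-yl]methyl acetate | CC(=O)OCc1c(OCc4ccc(OC)cc4)c2c(c3c1OC(=O)c1c(C)cc(OS(=O)(=O)C(F)(F)F)c([Si](C)(C)C)c1O3)C(OCc6ccc(OC)cc6)OC2=O | intermediate
25 | [(1S)-1,4-bis(4-methoxybenzyloxy)-8-methyl-3,7-dioxo-10-(trifluoromethanesulfonyloxy)-11-(trimethylsilyl)-1,3-dihydro-7H-isobenzofuro[4,5-b][1,4]benzodioxepin-5-yl]methyl acetate (ring A silyl triflate of the protected depsidone, key-step precursor) | CC(=O)OCc1c(OCc4ccc(OC)cc4)c2c(c3c1OC(=O)c1c(C)cc(OS(=O)(=O)C(F)(F)F)c([Si](C)(C)C)c1O3)[C@@H](OCc6ccc(OC)cc6)OC2=O | intermediate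
26 | ring A aryne from 25, triple bond between C10 and C11, (1S) (not isolated) | CC(=O)OCc1c(OCc4ccc(OC)cc4)c2c(c3c1OC(=O)C1=C(O3)C#CC=C1C)[C@@H](OCc6ccc(OC)cc6)OC2=O | intermediate
27 | benzoxete adduct of aryne 26 with DMF, O on C10 and CH(NMe2) on C11, (1S), aminal carbon unspecified (not isolated) | CC(=O)OCc1c(OCc4ccc(OC)cc4)c2c(c3c1OC(=O)c1c(C)cc5OC(N(C)C)c5c1O3)[C@@H](OCc6ccc(OC)cc6)OC2=O | intermediate
28 | o-quinone methide aminal, 10-oxo-11-(dimethylaminomethylidene) form of ring A, (1S) (not isolated) | CC(=O)OCc1c(OCc4ccc(OC)cc4)c2c(c3c1OC(=O)C1=C(O3)C(=CN(C)C)C(=O)C=C1C)[C@@H](OCc6ccc(OC)cc6)OC2=O | intermediate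
29 | [(1S)-11-formyl-10-hydroxy-1,4-bis(4-methoxybenzyloxy)-8-methyl-3,7-dioxo-1,3-dihydro-7H-isobenzofuro[4,5-b][1,4]benzodioxepin-5-yl]methyl acetate (galbinic acid as ring B PMB ether and (S) PMB acetal) | CC(=O)OCc1c(OCc4ccc(OC)cc4)c2c(c3c1OC(=O)c1c(C)cc(O)c(C=O)c1O3)[C@@H](OCc6ccc(OC)cc6)OC2=O | intermediate
30 | galbinic acid, [(1S)-11-formyl-1,4,10-trihydroxy-8-methyl-3,7-dioxo-1,3-dihydro-7H-isobenzofuro[4,5-b][1,4]benzodioxepin-5-yl]methyl acetate | CC(=O)OCc1c(O)c2c(c3c1OC(=O)c1c(C)cc(O)c(C=O)c1O3)[C@@H](O)OC2=O | target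

Total: 20 steps. Longest linear sequence: 16 steps (8 to 30, steps 5–20); the ring A branch (1 to 7, steps 1–4) joins at step 11.

Steps most likely to fail

1. Step 11. The C–O coupling joins two partners that each carry two ortho substituents and may be too slow; at the temperature it then needs, silicon can be lost from the phenoxide (C-to-O silyl shift, then protonation) before the ether forms. The fallback sets out from 16 and 7 and returns at 21: the ester bond is made first and the ether bond is closed intramolecularly. Bromide 16 is saponified as in step 12 (LiOH, then acid) to the racemic bromo lactol 5-(allyloxy)-4-bromo-3-hydroxy-7-(4-methoxybenzyloxy)-6-[(tert-butyldimethylsilyloxy)methyl]isobenzofuran-1(3H)-one F1, which is acetalised as in step 13 (4-methoxybenzyl alcohol, PPTS) to the racemic bromo acetal 5-(allyloxy)-4-bromo-3,7-bis(4-methoxybenzyloxy)-6-[(tert-butyldimethylsilyloxy)methyl]isobenzofuran-1(3H)-one F2 and deallylated (Pd(PPh3)4, TolSO2Na) to the bromophenol 4-bromo-5-hydroxy-3,7-bis(4-methoxybenzyloxy)-6-[(tert-butyldimethylsilyloxy)methyl]isobenzofuran-1(3H)-one F3. Phenol 7 is deallylated under the same conditions to 2,4-dihydroxy-6-methyl-3-(trimethylsilyl)benzoic acid F4. Carbodiimide esterification (DCC, toluene, rt) of F4 with F3, in which the silyl-flanked 4-OH of the acid is a poor competitor, gives the racemic depside 4-bromo-3,7-bis(4-methoxybenzyloxy)-1-oxo-6-[(tert-butyldimethylsilyloxy)methyl]-1,3-dihydroisobenzofuran-5-yl 2,4-dihydroxy-6-methyl-3-(trimethylsilyl)benzoate F5. Intramolecular copper-catalysed O-arylation (CuI, N,N-dimethylglycine, Cs2CO3, dioxane, 90 °C) then closes the seven-membered ring to 21, and the route resumes at step 16.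

2. Step 19. Fluoride or the liberated dimethylamine may open the aryl ester or the acetate faster than the aryne is formed and trapped, or the aryne may be intercepted by another nucleophile or take up DMF in the wrong orientation. The fallback sets out from 21 and returns at 29: it avoids the aryne and uses the silicon only to mark the position. NIS (MeCN, 0 °C) replaces SiMe3 by iodine (ipso iododesilylation, directed by the ortho phenol) to give the racemic iodophenol 5-[(tert-butyldimethylsilyloxy)methyl]-10-hydroxy-11-iodo-1,4-bis(4-methoxybenzyloxy)-8-methyl-1H-isobenzofuro[4,5-b][1,4]benzodioxepine-3,7-dione F6. Stille coupling with tributyl(vinyl)stannane (Pd(PPh3)4, toluene, 80 °C) gives the 11-vinyl phenol F7, and Lemieux–Johnson cleavage (OsO4 cat., NaIO4, 2,6-lutidine, dioxane/H2O) gives the 11-formyl-10-hydroxy silyl ether F8. HF·pyridine frees the 5-hydroxymethyl compound F9, and Ac2O/pyridine at 0 °C without DMAP acetylates the primary alcohol in preference to the phenol chelated to the aldehyde, giving racemic 29, F10. Resolution as in step 18 delivers 29.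

3. Step 2. Iodination may take place beside the methyl group, or twice, instead of between the two hydroxyls. The fallback sets out from 2 and returns at 6: both positions are brominated and one bromine is removed again. NBS (2.1 equiv, MeCN, 0 °C) gives allyl 3,5-dibromo-2,4-dihydroxy-6-methylbenzoate F11. Na2SO3 in buffered aqueous MeOH at rt reductively removes the bromine para to the 2-OH (the selectivity known from the conversion of 2,4,6-tribromoresorcinol into 2-bromoresorcinol) and leaves allyl 3-bromo-2,4-dihydroxy-6-methylbenzoate F12. Silylation with HMDS to allyl 3-bromo-6-methyl-2,4-bis(trimethylsilyloxy)benzoate F13, bromine–lithium exchange (n-BuLi, THF, −78 °C) and the same silyl shift through 5 then give 6.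

Further compounds
F1 | step 11 | 5-(allyloxy)-4-bromo-3-hydroxy-7-(4-methoxybenzyloxy)-6-[(tert-butyldimethylsilyloxy)methyl]isobenzofuran-1(3H)-one, racemic | OC1OC(=O)c2c1c(Br)c(OCC=C)c(CO[Si](C)(C)C(C)(C)C)c2OCc1ccc(OC)cc1
F2 | step 11 | 5-(allyloxy)-4-bromo-3,7-bis(4-methoxybenzyloxy)-6-[(tert-butyldimethylsilyloxy)methyl]isobenzofuran-1(3H)-one, racemic | COc1ccc(COC2OC(=O)c3c2c(Br)c(OCC=C)c(CO[Si](C)(C)C(C)(C)C)c3OCc2ccc(OC)cc2)cc1
F3 | step 11 | 4-bromo-5-hydroxy-3,7-bis(4-methoxybenzyloxy)-6-[(tert-butyldimethylsilyloxy)methyl]isobenzofuran-1(3H)-one, racemic | COc1ccc(COC2OC(=O)c3c2c(Br)c(O)c(CO[Si](C)(C)C(C)(C)C)c3OCc2ccc(OC)cc2)cc1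
F4 | step 11 | 2,4-dihydroxy-6-methyl-3-(trimethylsilyl)benzoic acid | Cc1cc(O)c([Si](C)(C)C)c(O)c1C(=O)O
F5 | step 11 | 4-bromo-3,7-bis(4-methoxybenzyloxy)-1-oxo-6-[(tert-butyldimethylsilyloxy)methyl]-1,3-dihydroisobenzofuran-5-yl 2,4-dihydroxy-6-methyl-3-(trimethylsilyl)benzoate, racemic | Cc1cc(O)c([Si](C)(C)C)c(O)c1C(=O)Oc1c(Br)c2C(OCc3ccc(OC)cc3)OC(=O)c2c(OCc2ccc(OC)cc2)c1CO[Si](C)(C)C(C)(C)C
F6 | step 19 | rac-5-[(tert-butyldimethylsilyloxy)methyl]-10-hydroxy-11-iodo-1,4-bis(4-methoxybenzyloxy)-8-methyl-1H-isobenzofuro[4,5-b][1,4]benzodioxepine-3,7-dione | CC(C)(C)[Si](C)(C)OCc1c(OCc4ccc(OC)cc4)c2c(c3c1OC(=O)c1c(C)cc(O)c(I)c1O3)C(OCc6ccc(OC)cc6)OC2=O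
F7 | step 19 | rac-5-[(tert-butyldimethylsilyloxy)methyl]-11-ethenyl-10-hydroxy-1,4-bis(4-methoxybenzyloxy)-8-methyl-1H-isobenzofuro[4,5-b][1,4]benzodioxepine-3,7-dione | CC(C)(C)[Si](C)(C)OCc1c(OCc4ccc(OC)cc4)c2c(c3c1OC(=O)c1c(C)cc(O)c(C=C)c1O3)C(OCc6ccc(OC)cc6)OC2=O
F8 | step 19 | rac-5-[(tert-butyldimethylsilyloxy)methyl]-10-hydroxy-1,4-bis(4-methoxybenzyloxy)-8-methyl-3,7-dioxo-1,3-dihydro-7H-isobenzofuro[4,5-b][1,4]benzodioxepine-11-carbaldehyde | CC(C)(C)[Si](C)(C)OCc1c(OCc4ccc(OC)cc4)c2c(c3c1OC(=O)c1c(C)cc(O)c(C=O)c1O3)C(OCc6ccc(OC)cc6)OC2=O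
F9 | step 19 | rac-10-hydroxy-5-(hydroxymethyl)-1,4-bis(4-methoxybenzyloxy)-8-methyl-3,7-dioxo-1,3-dihydro-7H-isobenzofuro[4,5-b][1,4]benzodioxepine-11-carbaldehyde | OCc1c(OCc4ccc(OC)cc4)c2c(c3c1OC(=O)c1c(C)cc(O)c(C=O)c1O3)C(OCc6ccc(OC)cc6)OC2=O
F10 | step 19 | rac-[11-formyl-10-hydroxy-1,4-bis(4-methoxybenzyloxy)-8-methyl-3,7-dioxo-1,3-dihydro-7H-isobenzofuro[4,5-b][1,4]benzodioxepin-5-yl]methyl acetate (racemic 29) | CC(=O)OCc1c(OCc4ccc(OC)cc4)c2c(c3c1OC(=O)c1c(C)cc(O)c(C=O)c1O3)C(OCc6ccc(OC)cc6)OC2=O
F11 | step 2 | allyl 3,5-dibromo-2,4-dihydroxy-6-methylbenzoate | C=CCOC(=O)c1c(C)c(Br)c(O)c(Br)c1O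
F12 | step 2 | allyl 3-bromo-2,4-dihydroxy-6-methylbenzoate | C=CCOC(=O)c1c(C)cc(O)c(Br)c1O
F13 | step 2 | allyl 3-bromo-6-methyl-2,4-bis(trimethylsilyloxy)benzoate | C=CCOC(=O)c1c(C)cc(O[Si](C)(C)C)c(Br)c1O[Si](C)(C)C
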